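**Easy step.** I began with the easy step, the bookkeeping of L + J -> D, in flasks where the enzyme G turns L into J and may itself fall away to a form Z. That step takes one point of J and one of L and makes two points of D. So D needs only a correction: M = J + D/2 counts what G has ever made, and the side step leaves it unchanged. J − L equals 2M minus the whole charge.

common to all: L 0.10 M (fed, over 15 min)

| flask | G | temperature | remark | time |
|---|---|---|---|---|
| green | 6.0 × 10⁻⁴ mol% | 11 °C | run made earlier |  |
| teal | 0.0024 mol% | 25 °C | run made earlier |  |
| Tuesday's | 0.0012 mol% |  | at 5 °C until 15 min, from then on at 30 °C | 5.0 h |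
| Thursday's | 0.0012 mol% |  | at 30 °C throughout | 5.0 h |

- green (time / h: J / %, D / %): 0.250: 45.8, 0.9; 0.833: 80.3, 5.8; 1.33: 83.1, 7.8; 2.00: 83.4, 10.6; 3.00: 83.3, 12.0; 4.00: 83.5, 14.5; 5.00: 82.8, 14.9
- teal (time / min: J / %, D / %): 10.0: 34.3, 1.0; 15.0: 62.0, 3.8; 20.0: 73.9, 5.2; 30.0: 78.2, 7.9; 40.0: 78.1, 10.7; 60.0: 76.9, 14.7; 120: 73.4, 21.8

(scatter of a reading: 0.3 percentage points)

- a species is counted by the L in it: one D counts as two
- what was read earlier has a scatter of 0.3 percentage points, one standard deviation
- steps that have been proposed: G -> Z; L + G -> J + G; L + J -> D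
- percentages count the whole charge, also what has not yet gone in

- which of the two ends with the higher share of J in all that became J or D ("neither" if they lie within 2 percentage points) (Tuesday's / Thursday's / neither)
- share of J in all that became J or D, Tuesday's
- share of J in all that became J or D, Thursday's

**Reading M.** Teal's J fell from 76.9% to 73.4%, yet M read 84.3% after 60.0 min and 84.3% after 120 min, equal within scatter. I carried this final output M of teal, scaled by loading. That holds the turnover number, M per G, fixed.

**Turned round.** For Thursday's to win, I reckoned, its M should exceed Tuesday's. Thursday's loading is half of teal's, so scaling gave 42.1%, and its 30 °C is warmer than teal's 25 °C. That lies below half of the charge, so I expected L to outlast J in Thursday's. For Tuesday's I took green's M at the end of the feed, 46.2%, since Tuesday's loading is twice green's while its feed runs colder. This estimate, taken before any warm stage, stood higher than my estimate for Thursday's by 4.1 percentage points, so I chose Tuesday's.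

**The forecast.** It said Tuesday's, with 85% against 17%, and held for Thursday's that “the enzyme dies during feeding”.

**Result.** Tuesday's ended at 58.0% and Thursday's at 6.27%, so Tuesday's came out higher.

    G → Z (k = 2.49 × 10⁻⁴ /min, Ea = 187 kJ/mol)
    L + G → J + G, rate k2*[L]^2.5*[G]/(1 + ([L]/Kh2)^2.5) (0.137 M, k = 2.29 × 10⁵ /M².5/s, Ea = 20.0 kJ/mol)
    L + J → D (k = 0.0259 /M/min, Ea = 54.0 kJ/mol)
    (constants at 5 °C)

Thursday's still held L 32.8% beside J 4.21%, and after 50.0 h its share was 0%. Its M was 35.7%, against the scaled 42.1%. The neighbour with 4.8 × 10⁻⁴ mol% of G, scaled from teal's M the same way, gave 16.9%; it ended with L 61.2% and M at 19.7%.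

(The earlier runs and the new flask were computed for substances that don't exist.)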